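The seven-membered ring (C1, C5–C10) is read as a masked cyclohepta-1,4-diene. C8=C9 is already present, and the C6 carbinol is the reduced form of the enol C5=C6. Quaternary C1 and carbinol C10 are joined between the two alkenes. Disconnecting C7–C8 and C1–C10 gives a 2-(1-ethoxyvinyl)-3-methylcyclopentenone, with the five-membered ring intact, and an (E)-4-alkoxyvinyl diazoacetate. In one flask a chiral dirhodium vinylcarbenoid cyclopropanates the enol ether and the cis-divinylcyclopropane expands by a Cope shift. This closes the ring, makes both bonds and sets C1 and C10. The vinylogous ester so formed then serves to build C4, C5 and C6.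

Key step: step 6

**Numbering and conventions**
- C1 carries the angular methyl, and C2 and C3 are the ring methylenes.
- C4 bears OH and isopropyl, and C5 is the ring-fusion CH.
- C6 bears the aroyloxy group, and C7 is CH2.
- C8 (methyl) is doubly bonded to C9, and C10 bears the angeloyloxy group.
- β is the face of the C1 methyl group and α is the other face.
- The target is 4β-OH, 5α-H, 6α-O, 10α-O, that is (1S,4R,5S,6S,10R).
- PMB = 4-methoxybenzyl.

Assumption: the (S)-prolinate catalyst is assigned by analogy with the known sense of induction of this catalyst family with styrene-type alkenes; if the sense proved opposite, the equally available antipode would be used (the same holds for the auxiliary in the fallback to step 6).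

**Design points**
- **C6 oxygen as an ethyl enol ether.** After ring expansion this oxygen is part of a vinylogous ester. A vinylogous silyl ester would not survive chromatography, amide base or organometallic reagents. The small ethoxy group also leaves the position syn to the carbenoid vinyl group to the larger cyclopentenyl substituent.
- **Diene by cross-coupling.** Enol silylation of 2-acetyl-3-methylcyclopentenone could equally engage the ring ketone or the γ-positions.
- **Diazo ester through the 3-oxo ester.** A conjugated 4-alkoxycrotonate is too weakly acidic for amine-promoted diazo transfer and would give no control of the enol ether geometry.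
- **Isopropyl by cross-coupling at C4.** Isopropyl-lithium, -magnesium or -cerium reagents would not distinguish the C4 vinylogous ester carbonyl from the C8 methyl ester.
- **No base while C6 is a ketone.** A C7 dienolate would expel the C10 ether or move C8=C9 into conjugation.
- **Ester kept until C4–C6 are finished.** It keeps C8=C9 electron-poor.

## Route

Step 1
Reactants: 1 2-bromo-3-methylcyclopent-2-en-1-one; 2 tributyl(1-ethoxyvinyl)stannane
Product: 3 2-(1-ethoxyvinyl)-3-methylcyclopent-2-en-1-one
Conditions: PdCl2(PPh3)2 (5 mol %), toluene, 100 °C; Et3N-deactivated SiO2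
Reagents that add atoms: none
Why: Stille coupling of an α-bromoenone with an α-alkoxyvinylstannane is routine and fixes the enol ether at C6=C7 without any enolisation step, so the ring ketone and the γ-positions cannot compete; no stereocentre is formed.

Step 2
Reactants: 4 4-methoxybenzyl alcohol; 5 methyl 4-chloro-3-oxobutanoate
Product: 7 methyl 4-[(4-methoxybenzyl)oxy]-3-oxobutanoate, via sodium 4-methoxybenzyl oxide 6 (not isolated)
Conditions: NaH (2.2 equiv), THF, 0 °C; then 5, 0 °C to rt; 1 M HCl quench
Reagents that add atoms: sodium hydride [Na+].[H-] (sodium of 6)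
Why: Williamson-type displacement of chloride from the sodium enolate of a 4-chloroacetoacetate by an alkoxide is the standard entry to 4-alkoxyacetoacetates, the second equivalent of base masking the keto ester as its enolate; no stereocentre is formed.

Step 3
Reactants: 7 methyl 4-[(4-methoxybenzyl)oxy]-3-oxobutanoate
Product: 8 methyl 2-diazo-4-[(4-methoxybenzyl)oxy]-3-oxobutanoate
Conditions: p-ABSA, Et3N, MeCN, 0 °C to rt
Reagents that add atoms: 4-acetamidobenzenesulfonyl azide CC(=O)Nc1ccc(cc1)S(=O)(=O)N=[N+]=[N-]
Why: Regitz diazo transfer to an active methylene compound needs only an amine base because the C–H lies between two carbonyl groups.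

Step 4
Reactants: 8 methyl 2-diazo-4-[(4-methoxybenzyl)oxy]-3-oxobutanoate
Product: 9 methyl 2-diazo-3-hydroxy-4-[(4-methoxybenzyl)oxy]butanoate (racemic)
Conditions: NaBH4, MeOH, 0 °C
Reagents that add atoms: none
Why: Borohydride reduction of the ketone of a 2-diazo-3-oxo ester leaves the diazo group and the ester intact, and the racemic carbinol centre is destroyed in step 5.

Step 5
Reactants: 9 methyl 2-diazo-3-hydroxy-4-[(4-methoxybenzyl)oxy]butanoate
Product: 10 methyl (E)-2-diazo-4-[(4-methoxybenzyl)oxy]but-3-enoate
Conditions: POCl3, Et3N, CH2Cl2, 0 °C; kept cold and used promptly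
Reagents that add atoms: none
Why: Dehydration of a 3-hydroxy-2-diazo ester through its dichlorophosphate is the classical route to vinyldiazoacetates, and elimination from the less crowded rotamer (ether oxygen anti to the diazo ester unit) should give the E enol ether on which the C10 configuration depends.

Step 6
Reactants: 3 2-(1-ethoxyvinyl)-3-methylcyclopent-2-en-1-one; 10 methyl (E)-2-diazo-4-[(4-methoxybenzyl)oxy]but-3-enoate
Product: 12 bicyclic vinylogous ester (1S,10R) with C4 ketone; C5=C6 ethyl enol ether; C8=C9 bearing CO2Me on C8; 10α-OPMB; 1β-methyl, via cis-divinylcyclopropane 11 (not isolated)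
Conditions: 3 (2 equiv), Rh2(S-DOSP)4 (1 mol %), hexanes/PhCF3, −20 °C, slow addition of 10; then 60 °C
Reagents that add atoms: none
Why: Loss of N2 from 10 at the dirhodium core gives a donor/acceptor vinylcarbenoid (C8) that adds in a concerted, asynchronous way to the electron-rich, unhindered C6=C7 enol ether of 3, placing the C9=C10 vinyl group and the cyclopentenyl group on the same face of cyclopropane 11. The closest known reaction type is the tandem vinyldiazoacetate cyclopropanation/divinylcyclopropane Cope rearrangement with dienes (formal 4+3 cycloaddition), known for 2-oxygenated dienes and for diene termini that become quaternary, so that only the 4-alkoxy group on the carbenoid is untried. The seven-membered ring closes by [3,3]-sigmatropic ring expansion through the endo-boat transition state, in which the strained, push–pull-weakened C6–C8 bond breaks as C1–C10 forms. The absolute configuration comes from the chiral carboxylate ligands, which select the face of the carbenoid and hence the configuration of 11, and the boat geometry passes this on to C1 and C10. The relative configuration is geometric: the E oxygen on C10 and ring carbon C2 (the C1 substituent trans to C6) both point outward in the boat and end up cis, so C10–O is trans to the C1 methyl group. The step needs chemoselectivity (the tetrasubstituted, ketone-deactivated C5=C1 bond is inert), cis-cyclopropane selectivity (the larger cyclopentenyl group, not the ethoxy group, sits syn to the vinyl donor) and the E geometry built into 10.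

Step 7
Reactants: 12 bicyclic vinylogous ester
Product: 14 cross-conjugated dienyl triflate (C3=C4–OTf; C5=C6–OEt), via lithium enolate 13 (not isolated)
Conditions: LiN(SiMe3)2, THF, −78 °C; then N-(5-chloropyridin-2-yl)bis(trifluoromethanesulfonimide), −78 to −20 °C
Reagents that add atoms: lithium hexamethyldisilazide [Li+].C[Si](C)(C)[N-][Si](C)(C)C (lithium of 13); N-(5-chloropyridin-2-yl)bis(trifluoromethanesulfonimide) FC(F)(F)S(=O)(=O)N(c1ccc(Cl)cn1)S(=O)(=O)C(F)(F)F
Why: Kinetic α′-deprotonation of a vinylogous ester (as in Stork–Danheiser alkylations) removes the C3 proton next to the lithium-bound carbonyl rather than the remote C7 protons, and O-sulfonylation of the enolate activates C4 for C–C bond formation without any reagent that would attack the C8 ester; C1 and C10 are untouched.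

Step 8
Reactants: 14 dienyl triflate
Product: 16 enone (1S,10R) with C4(iPr)=C5–C6=O; C8=C9–CO2Me; 10α-OPMB, via 2-ethoxydiene 15 (not isolated)
Conditions: iPrZnBr, Pd(dppf)Cl2 (5 mol %), LiCl, THF, 40 °C; then 1 M HCl, THF, rt
Reagents that add atoms: isopropylzinc bromide CC(C)[Zn]Br; water O
Why: Negishi coupling of an alkenyl triflate with a secondary alkylzinc halide under a wide-bite-angle diphosphine (fast reductive elimination, little isomerisation to n-propyl) tolerates the ester, and acid hydrolysis of the 2-ethoxydiene with protonation at the C3 terminus gives the conjugated enone, the net result of a Stork–Danheiser transposition.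

Step 9
Reactants: 16 enone
Product: 17 4β,5β-epoxy ketone
Conditions: DMDO (acetone solution), CH2Cl2, 0 °C to rt
Reagents that add atoms: dimethyldioxirane CC1(C)OO1
Why: Dioxirane epoxidation of an enone is neutral (base would trigger loss of the C10 ether through a C7 dienolate), C4=C5 is twisted out of conjugation by the isopropyl/carbonyl clash and is the most electron-rich alkene left (C8=C9 is an enoate), and oxygen should arrive on the convex β face, because the seven-membered ring with C10 and its ether folds over the α face, which sets C4–O as required.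

Step 10
Reactants: 17 4β,5β-epoxy ketone
Product: 18 trans-fused ketol (4β-OH; 5α-H; C6 ketone)
Conditions: SmI2 (2.2 equiv), THF/MeOH, −90 °C
Reagents that add atoms: none
Why: SmI2 reduction of an α,β-epoxy ketone cleaves only the C5–O bond from the ketyl, so C4–O keeps its configuration, and protonation of the trivalent samarium enolate is expected to end at the more stable trans-fused ketol, in which C6 avoids a cis isopropyl group and accepts a hydrogen bond from the C4 hydroxyl; this protonation is the weakest stereochemical point of the end game (see below).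

Step 11
Reactants: 18 trans-fused ketol
Product: 19 4β,6α-diol methyl ester
Conditions: Me4NBH(OAc)3, MeCN/AcOH 1:1, −30 °C
Reagents that add atoms: none
Why: In the Evans–Saksena reduction boron binds to the C4 hydroxyl by ligand exchange and delivers hydride intramolecularly to the β face of C6, giving the anti-1,3-diol (6α-OH), while ester, enoate alkene and PMB ether are inert to this mild acidic borohydride.

Step 12
Reactants: 19 4β,6α-diol methyl ester
Product: 20 triol (C8–CH2OH; 4β-OH; 6α-OH)
Conditions: iBu2AlH (5 equiv), CH2Cl2, −78 to −20 °C; aq. potassium sodium tartrate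
Reagents that add atoms: none
Why: 1,2-Reduction of an α,β-unsaturated ester to the allylic alcohol by iBu2AlH is standard, the two free hydroxyls merely consuming reagent, and no stereocentre changes.

Step 13
Reactants: 20 triol
Product: 22 10α-O-PMB 4β,6α-diol bearing the C8 methyl group, via allylic mesylate 21 (not isolated)
Conditions: MsCl (1.05 equiv), Et3N, THF, −40 °C; then LiEt3BH (5 equiv), −40 to 0 °C
Reagents that add atoms: methanesulfonyl chloride CS(=O)(=O)Cl (mesyl group of 21)
Why: The unhindered primary allylic hydroxyl is sulfonylated far faster than the hindered secondary and the tertiary one, and SN2 displacement of the mesylate by triethylborohydride at the primary carbon (SN2′ attack at C9 is blocked by the neighbouring C10 ether) turns the former ester carbon into the C8 methyl group.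

Step 14
Reactants: 22 10α-O-PMB 4β,6α-diol; 23 4-acetoxybenzoic acid
Product: 24 6α-(4-acetoxybenzoate) of 22
Conditions: DCC, DMAP, CH2Cl2, rt
Reagents that add atoms: none
Why: Steglich esterification acylates only the secondary 6α-hydroxyl because the C4 hydroxyl is tertiary and C10–O is still protected, and C6 keeps its configuration since its C–O bond is not broken.

Step 15
Reactants: 24 6α-(4-acetoxybenzoate)
Product: 25 10α-alcohol
Conditions: DDQ, CH2Cl2/pH 7 buffer, 0 °C
Reagents that add atoms: none
Why: Oxidative cleavage of a 4-methoxybenzyl ether by DDQ (hydride abstraction, then hydrolysis of the oxocarbenium ion) runs under buffered conditions that leave the esters, the tertiary alcohol and the trisubstituted alkene alone.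

Step 16
Reactants: 25 10α-alcohol; 26 angelic acid, (Z)-2-methylbut-2-enoic acid
Product: 28 10α-angelate 6α-(4-acetoxybenzoate), via mixed anhydride 27 (not isolated)
Conditions: 26, 2,4,6-trichlorobenzoyl chloride, Et3N, toluene, rt; then 25, 80 °C
Reagents that add atoms: 2,4,6-trichlorobenzoyl chloride O=C(Cl)c1c(Cl)cc(Cl)cc1Cl (aroyl group of 27)
Why: Yamaguchi-type acylation with the preformed mixed anhydride in hot toluene, without a nucleophilic pyridine catalyst, is the established way to make angelates of hindered alcohols without isomerisation to the tiglate; the tertiary C4 hydroxyl does not react and C10 keeps its configuration.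

Step 17
Reactants: 28 10α-angelate 6α-(4-acetoxybenzoate)
Product: 29 target CNP0273650.2
Conditions: NH4OAc, MeOH/H2O 4:1, rt
Reagents that add atoms: none
Why: Aryl acetates are cleaved by neutral ammonium acetate in aqueous methanol far faster than alkyl benzoates or angelates, so only the phenol is unmasked and neither a stereocentre nor the Z alkene is at risk.

## Compound list

1 | 2-bromo-3-methylcyclopent-2-en-1-one | CC1=C(Br)C(=O)CC1 | starting material
2 | tributyl(1-ethoxyvinyl)stannane | CCCC[Sn](CCCC)(CCCC)C(=C)OCC | starting material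
3 | 2-(1-ethoxyvinyl)-3-methylcyclopent-2-en-1-one | C=C(OCC)C1=C(C)CCC1=O | intermediate
4 | 4-methoxybenzyl alcohol | COc1ccc(CO)cc1 | starting material
5 | methyl 4-chloro-3-oxobutanoate | COC(=O)CC(=O)CCl | starting material
6 | sodium 4-methoxybenzyl oxide | [Na+].[O-]Cc1ccc(OC)cc1 | intermediate
7 | methyl 4-[(4-methoxybenzyl)oxy]-3-oxobutanoate | COC(=O)CC(=O)COCc1ccc(OC)cc1 | intermediate
8 | methyl 2-diazo-4-[(4-methoxybenzyl)oxy]-3-oxobutanoate | COC(=O)C(=[N+]=[N-])C(=O)COCc1ccc(OC)cc1 | intermediate
9 | methyl 2-diazo-3-hydroxy-4-[(4-methoxybenzyl)oxy]butanoate (racemic) | COC(=O)C(=[N+]=[N-])C(O)COCc1ccc(OC)cc1 | intermediate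
10 | methyl (E)-2-diazo-4-[(4-methoxybenzyl)oxy]but-3-enoate | COC(=O)C(=[N+]=[N-])/C=C/OCc1ccc(OC)cc1 | intermediate
11 | methyl (1S,2R)-2-ethoxy-1-[(E)-2-(PMB-oxy)vinyl]-2-(2-methyl-5-oxocyclopent-1-enyl)cyclopropane-1-carboxylate (vinyl and cyclopentenyl cis) | COC(=O)[C@]1(/C=C/OCc2ccc(OC)cc2)C[C@@]1(OCC)C3=C(C)CCC3=O | intermediate
12 | bicyclic vinylogous ester (1S,10R): C4 ketone, C5=C6 ethyl enol ether, C8=C9 with CO2Me on C8, 10α-OPMB, 1β-methyl | COc1ccc(CO[C@@H]2C=C(C(=O)OC)CC(OCC)=C3[C@]2(C)CCC3=O)cc1 | intermediate
13 | lithium C3=C4 enolate of 12 | COc1ccc(CO[C@@H]2C=C(C(=O)OC)CC(OCC)=C3[C@]2(C)CC=C3[O-])cc1.[Li+] | intermediate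
14 | C3=C4 enol triflate of 12 | COc1ccc(CO[C@@H]2C=C(C(=O)OC)CC(OCC)=C3[C@]2(C)CC=C3OS(=O)(=O)C(F)(F)F)cc1 | intermediate
15 | 4-isopropyl-6-ethoxy diene (C3=C4, C5=C6) | COc1ccc(CO[C@@H]2C=C(C(=O)OC)CC(OCC)=C3[C@]2(C)CC=C3C(C)C)cc1 | intermediate
16 | enone: C4(iPr)=C5–C6=O, C8=C9–CO2Me, 10α-OPMB | COc1ccc(CO[C@@H]2C=C(C(=O)OC)CC(=O)C3=C(C(C)C)CC[C@@]32C)cc1 | intermediate
17 | 4β,5β-epoxy-6-ketone | COc1ccc(CO[C@@H]2C=C(C(=O)OC)CC(=O)[C@@]34O[C@@]4(C(C)C)CC[C@@]32C)cc1 | intermediate
18 | trans-fused ketol: 4β-OH, 5α-H, C6 ketone | COc1ccc(CO[C@@H]2C=C(C(=O)OC)CC(=O)[C@@H]3[C@]2(C)CC[C@@]3(O)C(C)C)cc1 | intermediate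
19 | 4β,6α-diol methyl ester | COc1ccc(CO[C@@H]2C=C(C(=O)OC)C[C@H](O)[C@@H]3[C@]2(C)CC[C@@]3(O)C(C)C)cc1 | intermediate
20 | triol with C8–CH2OH | COc1ccc(CO[C@@H]2C=C(CO)C[C@H](O)[C@@H]3[C@]2(C)CC[C@@]3(O)C(C)C)cc1 | intermediate
21 | primary allylic mesylate of 20 | COc1ccc(CO[C@@H]2C=C(COS(C)(=O)=O)C[C@H](O)[C@@H]3[C@]2(C)CC[C@@]3(O)C(C)C)cc1 | intermediate
22 | 10α-O-PMB 4β,6α-diol with C8 methyl | COc1ccc(CO[C@@H]2C=C(C)C[C@H](O)[C@@H]3[C@]2(C)CC[C@@]3(O)C(C)C)cc1 | intermediate
23 | 4-acetoxybenzoic acid | CC(=O)Oc1ccc(cc1)C(=O)O | starting material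
24 | 6α-(4-acetoxybenzoate) of 22 | COc1ccc(CO[C@@H]2C=C(C)C[C@H](OC(=O)c4ccc(OC(C)=O)cc4)[C@@H]3[C@]2(C)CC[C@@]3(O)C(C)C)cc1 | intermediate
25 | 10α-alcohol 6α-(4-acetoxybenzoate) | O[C@@H]1C=C(C)C[C@H](OC(=O)c2ccc(OC(C)=O)cc2)[C@@H]2[C@]1(C)CC[C@@]2(O)C(C)C | intermediate
26 | angelic acid | C/C=C(/C)C(=O)O | starting material
27 | angelic 2,4,6-trichlorobenzoic anhydride | C/C=C(/C)C(=O)OC(=O)c1c(Cl)cc(Cl)cc1Cl | intermediate
28 | 10α-angelate 6α-(4-acetoxybenzoate) | C/C=C(/C)C(=O)O[C@@H]1C=C(C)C[C@H](OC(=O)c2ccc(OC(C)=O)cc2)[C@@H]2[C@]1(C)CC[C@@]2(O)C(C)C | intermediate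
29 | CNP0273650.2, (1S,4R,5S,6S,10R) | C/C=C(/C)C(=O)O[C@@H]1C=C(C)C[C@H](OC(=O)c2ccc(O)cc2)[C@@H]2[C@]1(C)CC[C@@]2(O)C(C)C | target

Total steps: 17. Longest linear sequence: 16 (steps 2–17, from 4 and 5).

## Steps most likely to fail

**Step 6.**
- The enol ether may attack the carbenoid at its vinylogous terminus.
- The push–pull cyclopropane may open heterolytically. This would divert material to five-membered rings and, if a trans-cyclopropane has to epimerise through the ring-opened form, would erode enantiomeric purity.
- The inward-pointing C1 methyl group slows the boat Cope shift.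
- The chiral catalyst may read the new alkoxyvinyl carbenoid poorly.

The fallback moves stereocontrol from the catalyst to a covalently bound auxiliary. It sets out from 7 and returns at 12. Keto ester 7 is transesterified with (S)-pantolactone (DMAP, toluene, reflux) to the pantolactonyl keto ester F1. This is carried through diazo transfer to the diazo keto ester F2, borohydride reduction to the diazo alcohol F3, and POCl3/Et3N dehydration to the auxiliary-bearing vinyldiazoacetate F4. Decomposition of F4 by achiral Rh2(O2CC7H15)4 in pentane in the presence of 3 relies on the lactone carbonyl of the auxiliary shielding one face of the carbenoid. This is a known diastereoselective version of the same cyclopropanation/Cope sequence. It gives the pantolactonyl cycloadduct F5, from which a minor diastereomer can be removed by chromatography or crystallisation. Ti(OiPr)4-catalysed methanolysis of the activated ester then gives 12.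

**Step 10.** Kinetic protonation of the enolate on the convex β face, helped by the samarium-bound C4 oxygen, would lead to the cis ring fusion. Later correction is not possible, since base sets off C7 enolisation with loss of the C10 ether and acid dehydrates the ketol.

The fallback avoids any enolate and installs C5–H stereospecifically. It sets out from 16 and returns at 18, bypassing steps 9 and 10. CBS reduction of 16 with (S)-2-methyl-CBS-oxazaborolidine and catecholborane (toluene, −78 °C) overrides the convex-face bias and gives the 6β-allylic alcohol F6. VO(acac)2/tBuOOH epoxidation, directed by the 6β-hydroxyl and matched with the convex face, gives the 4β,5β-epoxy-6β-alcohol F7. BF3·OEt2 (CH2Cl2, −78 °C) then triggers a semipinacol rearrangement of the 2,3-epoxy alcohol. The α-oriented C6 hydrogen migrates to C5 anti to the breaking C5–O bond, giving 18 with 5α-H and 4β-OH.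

**Step 9.**
- Oxygen transfer to the hindered, still partly conjugated alkene may be slow.
- Benzylic oxidation of the PMB ether may compete.
- Facial selectivity may be poor.

The fallback removes the deactivating carbonyl for the epoxidation. It sets out from 16 and returns at 17. Luche reduction (NaBH4, CeCl3·7H2O, MeOH, −78 °C; hydride from the convex face) gives the 6α-allylic alcohol F8. This is protected (Et3SiCl, imidazole) as the triethylsilyl ether F9. mCPBA/NaHCO3 then epoxidises the now electron-rich tetrasubstituted alkene, in preference to the enoate and anti to the α-oriented silyloxy and PMB-oxy groups, to give the β-epoxide silyl ether F10. Bu4NF releases the 4β,5β-epoxy-6α-alcohol F11, and Dess–Martin oxidation gives 17.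

## Further compounds

F1 | step 6 | (S)-pantolactonyl 4-[(4-methoxybenzyl)oxy]-3-oxobutanoate | COc1ccc(COCC(=O)CC(=O)O[C@@H]2C(=O)OCC2(C)C)cc1
F2 | step 6 | (S)-pantolactonyl 2-diazo-4-[(4-methoxybenzyl)oxy]-3-oxobutanoate | COc1ccc(COCC(=O)C(=[N+]=[N-])C(=O)O[C@@H]2C(=O)OCC2(C)C)cc1
F3 | step 6 | (S)-pantolactonyl 2-diazo-3-hydroxy-4-[(4-methoxybenzyl)oxy]butanoate (carbinol epimers) | COc1ccc(COCC(O)C(=[N+]=[N-])C(=O)O[C@@H]2C(=O)OCC2(C)C)cc1
F4 | step 6 | (S)-pantolactonyl (E)-2-diazo-4-[(4-methoxybenzyl)oxy]but-3-enoate | COc1ccc(CO/C=C/C(=[N+]=[N-])C(=O)O[C@@H]2C(=O)OCC2(C)C)cc1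
F5 | step 6 | (S)-pantolactonyl ester analogue of 12 | COc1ccc(CO[C@@H]2C=C(C(=O)O[C@@H]4C(=O)OCC4(C)C)CC(OCC)=C3[C@]2(C)CCC3=O)cc1
F6 | step 10 | 6β-allylic alcohol from 16 | COc1ccc(CO[C@@H]2C=C(C(=O)OC)C[C@@H](O)C3=C(C(C)C)CC[C@@]32C)cc1
F7 | step 10 | 4β,5β-epoxy-6β-alcohol | COc1ccc(CO[C@@H]2C=C(C(=O)OC)C[C@@H](O)[C@@]34O[C@@]4(C(C)C)CC[C@@]32C)cc1
F8 | step 9 | 6α-allylic alcohol from 16 | COc1ccc(CO[C@@H]2C=C(C(=O)OC)C[C@H](O)C3=C(C(C)C)CC[C@@]32C)cc1
F9 | step 9 | 6α-triethylsilyl ether of F8 | COc1ccc(CO[C@@H]2C=C(C(=O)OC)C[C@H](O[Si](CC)(CC)CC)C3=C(C(C)C)CC[C@@]32C)cc1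
F10 | step 9 | 4β,5β-epoxide of F9 | COc1ccc(CO[C@@H]2C=C(C(=O)OC)C[C@H](O[Si](CC)(CC)CC)[C@@]34O[C@@]4(C(C)C)CC[C@@]32C)cc1
F11 | step 9 | 4β,5β-epoxy-6α-alcohol | COc1ccc(CO[C@@H]2C=C(C(=O)OC)C[C@H](O)[C@@]34O[C@@]4(C(C)C)CC[C@@]32C)cc1
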